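## Retrosynthetic overview

1. The only disconnection is the C16–O bond. The target is the 16-acetoxy derivative of (−)-copalic acid 1 (ent-labdane series, 5R,9R,10R), whose C16 methyl lies cis to the CO2H across C13=C14.
2. Forward: the carboxylate of 1 holds palladium next to C16 (palladacycle 2) and acetate is delivered to that carbon, giving 3. The skeleton, the 13,14-geometry and all three stereocentres come from 1.
3. Rings: none is formed. The trans-decalin (rings A and B) with its 8(17)-methylidene is taken intact from 1. Sclareol and sclareolide belong to the antipodal series and would give the wrong enantiomer.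

Assumption: 1 is bought as a catalogue natural product; it is the main diterpene acid of commercial copaiba balsam, from which it can also be obtained in multigram lots by base extraction and chromatography.

## Route

Step 1
Reactants: 1 (−)-copalic acid (ent-labda-8(17),13E-dien-15-oic acid)
Product: 3 16-acetoxy-ent-labda-8(17),13Z-dien-15-oic acid (target), via C16 palladacycle 2 (not isolated)
Conditions: Pd(OAc)2 (10 mol%), N-acetylglycine (20 mol%), PhI(OAc)2 (1.5 equiv), KOAc (2 equiv), (CF3)2CHOH, 45 °C, dark; stop near 70% conversion and recover 1
Reagents that add atoms: (diacetoxyiodo)benzene, CC(=O)OI(OC(C)=O)c1ccccc1 (net donor of the acetoxy group; its acetate exchanges with the KOAc buffer, CC(=O)[O-].[K+])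
Why: Proposed new method: a carboxylate-directed, Pd(OAc)2-catalysed C–H acetoxylation carried one vinylogous position further than known, onto the allylic γ-methyl of a free β-methyl-α,β-unsaturated acid; the potassium carboxylate of 1 binds divalent palladium, the rigid C13=C14 bond puts only C16 (cis to CO2H) within reach (C12 is trans, the 8(17)-alkene is remote), and N-acetylglycine-assisted concerted metalation–deprotonation of this allylic C–H gives the six-membered σ-allyl palladacycle 2; PhI(OAc)2 oxidises 2 to tetravalent palladium, from which a monodentate acetate dissociates and displaces the metal at C16 in an SN2-type C–O reductive elimination while the chelating substrate carboxylate stays on the metal (so closure to the butenolide should be the slower path); neither C13=C14 nor C5, C9 or C10 is touched, so the geometry and all three stereocentres of 1 are kept and no new stereocentre arises (the descriptor changes from 13E to 13Z only because CH2OAc outranks C12); the closest known reaction types are the ligand-enabled β-C(sp3)–H acyloxylation and lactonisation of free aliphatic acids and the carboxylate-directed benzylic C–H lactonisation of 2-methylbenzoic acids.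

## Compound list

1 | (−)-copalic acid = ent-labda-8(17),13E-dien-15-oic acid; (2E)-3-methyl-5-[(1R,4aR,8aR)-5,5,8a-trimethyl-2-methylidenedecahydronaphthalen-1-yl]pent-2-enoic acid | C=C1CC[C@@H]2C(C)(C)CCC[C@@]2(C)[C@@H]1CC/C(C)=C/C(=O)O | starting material

2 | six-membered palladacycle of 1: Pd bound to C16 and to the carboxylate oxygen, C13=C14 inside the ring (divalent palladium; amino acid ligand not drawn) | C=C1CC[C@@H]2C(C)(C)CCC[C@@]2(C)[C@@H]1CC/C1=C/C(=O)O[Pd]C1 | intermediate

3 | 16-acetoxy-ent-labda-8(17),13Z-dien-15-oic acid; (2Z)-3-(acetoxymethyl)-5-[(1R,4aR,8aR)-5,5,8a-trimethyl-2-methylidenedecahydronaphthalen-1-yl]pent-2-enoic acid | C=C1CC[C@@H]2C(C)(C)CCC[C@@]2(C)[C@@H]1CC/C(=C/C(=O)O)COC(C)=O | target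

## Step count and risk

Total step count: 1. Longest linear sequence: 1 step.

Steps most likely to fail: the route has one step, so there is one entry.

Step 1 (the proposed new step). Two things can go wrong:
- After C–H cleavage the substrate's own carboxylate, not acetate, may close onto C16 and give the 15,16-butenolide, which cannot be reopened to 3 in a simple way.
- Undirected palladium or iodane chemistry may occur at the 8(17)-methylidene (allylic oxidation at C7, double-bond migration).

Fallback (known chemistry; enolate oxidation and allylic transposition in place of C–H activation; it sets out from 1 and comes back to the route at 3). Acid 1 is esterified under neutral conditions with O-tert-butyl N,N′-diisopropylisourea (CH2Cl2, rt) to give tert-butyl ent-labda-8(17),13E-dien-15-oate F1. LiN(iPr)2 in THF/DMPU at −78 °C removes a proton from the C16 methyl (the γ-carbon cis to the ester), and the dienolate is hydroxylated at the α-carbon with 2-(phenylsulfonyl)-3-phenyloxaziridine to give tert-butyl 14-hydroxy-ent-labda-8(17),13(16)-dien-15-oate F2 (both C14 epimers). Ac2O, pyridine and DMAP convert it to tert-butyl 14-acetoxy-ent-labda-8(17),13(16)-dien-15-oate F3. Pd(PPh3)4 (5 mol%, zerovalent palladium) in THF at 50 °C then moves the acetate from C14 to C16 through the π-allyl complex, driven by conjugation with the ester. This gives tert-butyl (13Z)-16-acetoxy-ent-labda-8(17),13-dien-15-oate F4 together with tert-butyl (13E)-16-acetoxy-ent-labda-8(17),13-dien-15-oate F5. The E/Z ratio is not controlled and may favour F5; F5 is separated and returned to the same catalyst, under which the two isomers interconvert. Finally TMSOTf/2,6-lutidine (CH2Cl2, 0 °C) followed by aqueous work-up cleaves the tert-butyl ester of F4 without touching the acetate or the 8(17)-alkene and gives 3.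

## Further compounds

F1 | step 1 | tert-butyl ent-labda-8(17),13E-dien-15-oate | C=C1CC[C@@H]2C(C)(C)CCC[C@@]2(C)[C@@H]1CC/C(C)=C/C(=O)OC(C)(C)C
F2 | step 1 | tert-butyl 14-hydroxy-ent-labda-8(17),13(16)-dien-15-oate (both C14 epimers) | C=C1CC[C@@H]2C(C)(C)CCC[C@@]2(C)[C@@H]1CCC(=C)C(O)C(=O)OC(C)(C)C
F3 | step 1 | tert-butyl 14-acetoxy-ent-labda-8(17),13(16)-dien-15-oate (both C14 epimers) | C=C1CC[C@@H]2C(C)(C)CCC[C@@]2(C)[C@@H]1CCC(=C)C(OC(C)=O)C(=O)OC(C)(C)C
F4 | step 1 | tert-butyl (13Z)-16-acetoxy-ent-labda-8(17),13-dien-15-oate | C=C1CC[C@@H]2C(C)(C)CCC[C@@]2(C)[C@@H]1CC/C(COC(C)=O)=C/C(=O)OC(C)(C)C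
F5 | step 1 | tert-butyl (13E)-16-acetoxy-ent-labda-8(17),13-dien-15-oate | C=C1CC[C@@H]2C(C)(C)CCC[C@@]2(C)[C@@H]1CC/C(COC(C)=O)=C\C(=O)OC(C)(C)C
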